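## Analysis of the target

Locants follow the acid chain C1–C14: C1 is the carboxyl carbon and the ring is O1–O2–C3–C4–C5–C6.

- The target is a 3,6-epidioxy acid. The 1,2-dioxane carries the CH2CO2H arm (C2, C1) on C3, a methyl on C4, and a methyl plus the C7–C14 chain on the quaternary C6.
- The chain holds two methyl-bearing allylic stereocentres (C8, C12), two E alkenes (C9=C10, C13=C14) and a terminal phenyl.
- There are five stereocentres: 3S, 4S, 6R in the ring and 8R, 12S in the chain. In the ring the C2 arm, the C4 methyl and the C7 arm are all cis. In the chair the C4 methyl and C7 are equatorial and the acetic acid arm is axial, so the target is the less stable C3 epimer.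
- The hardest centre is C6. It is a tertiary peroxide carbon whose two exocyclic carbon substituents (CH3 and CH2R) are almost equal in size, so a ring closure through a chair transition state cannot tell them apart.
- Sensitive groups: the O–O bond (reductants, low-valent metals, organometallics, radicals or carbanions β or γ to it), the C3–H (base-induced Kornblum–DeLaMare fragmentation), the β-peroxy carboxyl (retro-oxa-Michael) and the skipped diene/styrene.
- C7 is a CH2 on a quaternary carbon, so C8 cannot be attached by substitution at C7.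
- The feature the route is built on: C2–C7 with the two methyls on C4 and C6 is the carbon skeleton of m-xylene. The cis relation of C2 and C7 across the dioxane is exactly what results if C2 and C7 were once bonded to each other as the third bridge of a 2,3-dioxabicyclo[2.2.2]octane.

## Retrosynthetic reasoning

**26 ⇒ 25 ⇒ 24.** The acid is taken back to aldehyde 25 and this to dimethyl acetal 24. The β-peroxy carboxyl is then never exposed to base, and the C1 oxygen travels through the chain assembly as an inert acetal.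

**24 ⇒ 17 + 23.** The C9=C10 bond is cut (Julia–Kocienski olefination). This is the only E alkene flanked by a stereocentre on each side, so the cut gives two fragments with one stereocentre each outside the ring. The coupling conditions form only C=C and leave the peroxide alone.

**17 ⇒ 15 ⇒ 14 ⇒ 12 ⇒ 8 + 11.** C8 is set by auxiliary-controlled methylation α to a C9 acyl group. The C7–C8 bond comes from a Horner–Wadsworth–Emmons reaction of the C7 aldehyde 8 with phosphonate 11, followed by metal-free saturation. C7 therefore enters as an aldehyde on the quaternary C6 and ends as CH2 without any radical, cation or leaving group next to the peroxide.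

**8 ⇒ 7.** The C1 carbon is added to the C2 aldehyde of dialdehyde 7 by a one-carbon Wittig reaction. The two formyl groups of 7 differ in hindrance (C2 on a tertiary carbon, C7 on the quaternary C6), and that difference is used to address them one after the other.

**7 ⇒ 6 ⇒ 5.** The C2–C7 bond is re-formed in thought: 7 is the glycol-cleavage product of bicyclic diol 6, a 2,3-dioxabicyclo[2.2.2]octane. In this frame the C6 methyl (exo) and C7 (bridge) are different by connectivity, not by size. The C4 methyl of 5 comes from face-selective transfer hydrogenation of the C4=C5 bridge of 4.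

**4 ⇒ 3 ⇒ 2 ⇒ 1 (key).** The peroxide bridge of 4 is removed by a retro-[4+2] (sensitised photooxygenation forward). This leaves diene acetonide 3, the protected cis-dihydrodiol 2 of m-xylene 1. One cycloaddition forms both C–O bonds, the O–O ring, the quaternary C6 and C3, and the acetonide dictates the face. The precursor is two steps from a bulk arene.

**23 ⇒ 21 ⇒ 20 ⇒ 18 + 19.** The sulfone is taken back through the alcohol 21 to ester 20, whose C12 centre comes from an enantioselective rhodium-catalysed conjugate addition of boronic acid 18 to crotonate 19.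

## Alternatives that were turned down

**Alternative 1 (textbook):** cut O2–C3.
- Forward key step: 6-exo oxa-Michael addition of the C6 hydroperoxide of A1 onto its C2=C3 enoate. A1 would come from a C6 1,1-disubstituted alkene by cobalt-mediated hydroperoxysilylation (cobalt bis(2,2,6,6-tetramethylheptane-3,5-dionate), O2, Et3SiH).
- Turned down because the tertiary C6 radical captures O2 with no facial bias (CH3 against CH2R, only remote acyclic centres), so C6 would form as a near-equal mixture.
- The closure through a chair with the enoate equatorial places the acetate arm equatorial (3,4-trans), and the reversible addition equilibrates toward that same isomer. The target has the arm axial.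
- Two of three ring centres would be uncontrolled, and the mixtures would only be separated after the whole chain has been built.

**Alternative 2:** cut C6–O1 with stereospecific substitution.
- Forward key step: perhydrolysis of an enantioenriched C6–C7 epoxide at the tertiary carbon with inversion to give A2, then closure at C3.
- Turned down because it leaves a hydroxyl on C7 that the target lacks. A carbon radical β to the O–O bond collapses to an epoxide by displacement at oxygen, and ionic deoxygenation at a secondary carbon next to a quaternary centre is not feasible.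
- The same holds for C5 if the epoxide is placed on the other side. The C3 closure would still face the axial/equatorial problem of alternative 1.

**Alternative 3:** cut C6–C7.
- Forward key step: ionisation of peroxyketal A3 to the tertiary peroxycarbenium ion and addition of the chain as a silicon-based allyl nucleophile.
- Turned down because stereoelectronic (axial) attack on the half-chair with the C4 methyl pseudo-equatorial places the new C–C bond trans to the C4 methyl. This gives the C6 epimer of the target; the other half-chair would need a syn-diaxial methyl/nucleophile contact.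
- An allyl-type nucleophile bonds through its CH2 terminus and leaves C8 sp2 or without its methyl, so C8 would still have to be made afterwards.

Key step: step 3

## Remarks and assumptions

- Toluene dioxygenase is taken to oxidise m-xylene at C4–C5 with the same (1S,2R) sense that it shows with toluene.
- Compounds 8 and 12 are E/Z mixtures at the enol ether; the E isomer is drawn, and the geometry disappears in step 10.
- Main-line intermediates are named with the target locants (ring C3–C6), so the CIP letters change where substituent priorities change.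
- For step 14 the accepted facial model of the rhodium/BINAP conjugate addition (the S ligand gives (R)-3-substituted butanoates from E enoates) is used to choose the R ligand.

## Route

Step 1
Reactants: 1 m-xylene
Product: 2 (1S,2R)-3,5-dimethylcyclohexa-3,5-diene-1,2-diol
Conditions: E. coli JM109(pDTG601) whole cells (toluene dioxygenase), air, glucose, phosphate buffer pH 7.2, 30 °C, m-xylene fed as vapour
Reagents that add atoms: dioxygen, O=O
Why: Enzymatic arene cis-dihydroxylation; the dioxygenase oxidises the C4–C5 bond next to one methyl and sets both carbinol centres, and the host lacks the diol dehydrogenase so the dearomatised diol accumulates.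

Step 2
Reactants: 2 (1S,2R)-3,5-dimethylcyclohexa-3,5-diene-1,2-diol
Product: 3 (3aR,7aS)-2,2,4,6-tetramethyl-3a,7a-dihydro-1,3-benzodioxole
Conditions: Me2C(OMe)2, TsOH (cat.), acetone, 0 °C, used at once
Reagents that add atoms: 2,2-dimethoxypropane, COC(C)(C)OC
Why: Acid-catalysed transketalisation of a cis-1,2-diol; cold, short exposure avoids dehydration to the phenol and Diels–Alder dimerisation of the diene.

Step 3
Reactants: 3 (3aR,7aS)-2,2,4,6-tetramethyl-3a,7a-dihydro-1,3-benzodioxole
Product: 4 (1S,4R,7S,8R)-7,8-(isopropylidenedioxy)-1,5-dimethyl-2,3-dioxabicyclo[2.2.2]oct-5-ene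
Conditions: O2, hν (visible), 5,10,15,20-tetraphenylporphyrin (cat.), CH2Cl2, −40 °C
Reagents that add atoms: dioxygen, O=O
Why: Sensitised singlet oxygen adds to the ring-locked s-cis diene of 3 in a suprafacial [4+2] cycloaddition that forms the O–C3 and O–C6 bonds (target locants) in one event. The closest known reaction type is the photooxygenation of cyclohexa-1,3-dienes and of arene cis-dihydrodiol acetonides. The ring closed is the 1,2-dioxane itself, formed by cycloaddition as the peroxide bridge of a 2,3-dioxabicyclo[2.2.2]octene. The two new stereocentres (C3 and the quaternary C6) are cis to each other because the addition is suprafacial. Their sense relative to the diol carbons is set by approach anti to the cis-fused dioxolane, whose two oxygens and gem-dimethyl group cover the other face. The absolute configuration is therefore relayed from the enzymatic step. The step needs facial selectivity and cycloaddition in preference to the ene reaction at the allylic methyls; the acetonide secures the first, and the cisoid diene held in a six-membered ring with low temperature secures the second. The bicyclic frame also makes the C6 methyl (exo) and C7 (bridge) distinct by connectivity and prepares the face control for C4 in step 4.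

Step 4
Reactants: 4 (1S,4R,7S,8R)-7,8-(isopropylidenedioxy)-1,5-dimethyl-2,3-dioxabicyclo[2.2.2]oct-5-ene
Product: 5 (1S,4R,5S,7S,8R)-7,8-(isopropylidenedioxy)-1,5-dimethyl-2,3-dioxabicyclo[2.2.2]octane
Conditions: KO2CN=NCO2K (excess), AcOH, MeOH/CH2Cl2, 0 °C → rt
Reagents that add atoms: none
Why: Diimide transfers H2 in a concerted syn fashion and leaves the O–O bond untouched; the acetonide oxygens point into the inner face of the C4=C5 bridge, so hydrogen should arrive from the peroxide face and push the methyl toward the acetonide bridge, cis to the future C2 and C7 arms (C4 = S in the target). The trisubstituted alkene and the late methyl/oxygen compression call for a large excess.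

Step 5
Reactants: 5 (1S,4R,5S,7S,8R)-7,8-(isopropylidenedioxy)-1,5-dimethyl-2,3-dioxabicyclo[2.2.2]octane
Product: 7 (3R,4S,6S)-4,6-dimethyl-1,2-dioxane-3,6-dicarbaldehyde, via bicyclic peroxy diol 6 (not isolated)
Conditions: AcOH/H2O (4:1), 40 °C; then NaIO4, THF/pH 7 buffer, 0 °C
Reagents that add atoms: none
Why: Acetal hydrolysis followed by glycol cleavage of the rigid eclipsed cis-diol cuts the C2–C7 bond and releases the monocyclic dioxane with the two formyl arms cis; neutral buffer and cold work-up protect the α-peroxy aldehyde at C3 from Kornblum–DeLaMare fragmentation.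

Step 6
Reactants: 7 (3R,4S,6S)-4,6-dimethyl-1,2-dioxane-3,6-dicarbaldehyde
Product: 8 (3R,4S,6S)-3-(2-methoxyethenyl)-4,6-dimethyl-1,2-dioxane-6-carbaldehyde
Conditions: Ph3P(CH2OMe)Cl, KN(SiMe3)2, THF, 0 °C; ylide (1.05 equiv) added to 7 at −78 °C
Reagents that add atoms: (methoxymethyl)triphenylphosphonium chloride, COC[P+](c1ccccc1)(c1ccccc1)c1ccccc1.[Cl-]
Why: Wittig one-carbon homologation; the C2 aldehyde on a tertiary carbon should react faster than the C7 aldehyde on the quaternary C6, and addition at −78 °C should outrun deprotonation at C3.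

Step 7
Reactants: 9 (R)-4-benzyloxazolidin-2-one
Product: 10 (R)-4-benzyl-3-(2-bromoacetyl)oxazolidin-2-one
Conditions: nBuLi, THF, −78 °C; BrCH2COBr
Reagents that add atoms: bromoacetyl bromide, BrCC(Br)=O
Why: N-acylation of the lithiated oxazolidinone with the acid bromide, which reacts at the acyl carbon before the alkyl bromide.

Step 8
Reactants: 10 (R)-4-benzyl-3-(2-bromoacetyl)oxazolidin-2-one
Product: 11 diethyl {2-[(R)-4-benzyl-2-oxooxazolidin-3-yl]-2-oxoethyl}phosphonate
Conditions: P(OEt)3, toluene, 90 °C
Reagents that add atoms: triethyl phosphite, CCOP(OCC)OCC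
Why: Michaelis–Arbuzov reaction of an activated α-bromo carbonyl compound.

Step 9
Reactants: 8 (3R,4S,6S)-3-(2-methoxyethenyl)-4,6-dimethyl-1,2-dioxane-6-carbaldehyde; 11 diethyl {2-[(R)-4-benzyl-2-oxooxazolidin-3-yl]-2-oxoethyl}phosphonate
Product: 12 (R)-4-benzyl-3-{(E)-3-[(3R,4S,6S)-3-(2-methoxyethenyl)-4,6-dimethyl-1,2-dioxan-6-yl]prop-2-enoyl}oxazolidin-2-one
Conditions: LiCl, iPr2NEt, MeCN, rt
Reagents that add atoms: none
Why: Horner–Wadsworth–Emmons olefination under Masamune–Roush conditions; the amine base with lithium chelation gives the E enoyl imide and is mild enough for the peroxide and the hindered α-peroxy aldehyde.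

Step 10
Reactants: 12 (R)-4-benzyl-3-{(E)-3-[(3R,4S,6S)-3-(2-methoxyethenyl)-4,6-dimethyl-1,2-dioxan-6-yl]prop-2-enoyl}oxazolidin-2-one
Product: 14 (R)-4-benzyl-3-{3-[(3S,4S,6R)-3-(2,2-dimethoxyethyl)-4,6-dimethyl-1,2-dioxan-6-yl]propanoyl}oxazolidin-2-one, via dimethyl acetal enoyl imide 13 (not isolated)
Conditions: pyridinium p-toluenesulfonate (cat.), MeOH, rt; then KO2CN=NCO2K, AcOH, 0 °C → rt
Reagents that add atoms: methanol, CO
Why: Acid-catalysed addition of methanol converts the enol ether into the dimethyl acetal, which removes the E/Z mixture and the only other C=C bond; diimide then saturates C7=C8 without touching O–O, so C7 becomes CH2 by a closed-shell process.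

Step 11
Reactants: 14 (R)-4-benzyl-3-{3-[(3S,4S,6R)-3-(2,2-dimethoxyethyl)-4,6-dimethyl-1,2-dioxan-6-yl]propanoyl}oxazolidin-2-one
Product: 15 (R)-4-benzyl-3-{(2R)-3-[(3S,4S,6S)-3-(2,2-dimethoxyethyl)-4,6-dimethyl-1,2-dioxan-6-yl]-2-methylpropanoyl}oxazolidin-2-one
Conditions: NaN(SiMe3)2, THF, −78 °C; MeI (excess), −78 °C
Reagents that add atoms: iodomethane, CI
Why: Evans alkylation; the chelated Z sodium enolate is shielded on one face by the benzyl group of the R auxiliary, so methyl should enter from the other face and give 8R. Low temperature and excess iodomethane are meant to outrun attack of the enolate on the γ O–O bond.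

Step 12
Reactants: 15 (R)-4-benzyl-3-{(2R)-3-[(3S,4S,6S)-3-(2,2-dimethoxyethyl)-4,6-dimethyl-1,2-dioxan-6-yl]-2-methylpropanoyl}oxazolidin-2-one
Product: 16 (2R)-3-[(3S,4S,6R)-3-(2,2-dimethoxyethyl)-4,6-dimethyl-1,2-dioxan-6-yl]-2-methylpropan-1-ol
Conditions: NaBH4, THF/H2O (4:1), 0 °C → rt
Reagents that add atoms: none
Why: Reductive cleavage of the N-acyl oxazolidinone with borohydride, a reagent that does not reduce dialkyl peroxides or acetals; the auxiliary is recovered.

Step 13
Reactants: 16 (2R)-3-[(3S,4S,6R)-3-(2,2-dimethoxyethyl)-4,6-dimethyl-1,2-dioxan-6-yl]-2-methylpropan-1-ol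
Product: 17 (2R)-3-[(3S,4S,6S)-3-(2,2-dimethoxyethyl)-4,6-dimethyl-1,2-dioxan-6-yl]-2-methylpropanal
Conditions: Dess–Martin periodinane, NaHCO3, CH2Cl2, 0 °C
Reagents that add atoms: none
Why: Buffered hypervalent iodine oxidation gives the α-methyl aldehyde without epimerisation at C8 and without affecting the peroxide.

Step 14
Reactants: 18 (E)-2-phenylvinylboronic acid; 19 tert-butyl (E)-but-2-enoate
Product: 20 tert-butyl (3S,4E)-3-methyl-5-phenylpent-4-enoate
Conditions: Rh(acac)(C2H4)2 (3 mol%), (R)-2,2'-bis(diphenylphosphino)-1,1'-binaphthyl, dioxane/H2O (10:1), 100 °C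
Reagents that add atoms: none
Why: Hayashi–Miyaura conjugate addition; the alkenyl–rhodium species inserts the enoate on the face chosen by the ligand and protonolysis releases the ester, so C12 is set by the catalyst and the styrene E geometry is carried over from 18.

Step 15
Reactants: 20 tert-butyl (3S,4E)-3-methyl-5-phenylpent-4-enoate
Product: 21 (3S,4E)-3-methyl-5-phenylpent-4-en-1-ol
Conditions: LiAlH4, THF, 0 °C
Reagents that add atoms: none
Why: Hydride reduction of the ester; the isolated stereocentre and the styrene are untouched.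

Step 16
Reactants: 21 (3S,4E)-3-methyl-5-phenylpent-4-en-1-ol
Product: 22 5-{[(3S,4E)-3-methyl-5-phenylpent-4-en-1-yl]sulfanyl}-1-phenyl-1H-tetrazole
Conditions: 1-phenyl-1H-tetrazole-5-thiol, PPh3, iPrO2CN=NCO2iPr, THF, 0 °C → rt
Reagents that add atoms: 1-phenyl-1H-tetrazole-5-thiol, Sc1nnnn1-c1ccccc1
Why: Mitsunobu thioetherification of a primary alcohol.

Step 17
Reactants: 22 5-{[(3S,4E)-3-methyl-5-phenylpent-4-en-1-yl]sulfanyl}-1-phenyl-1H-tetrazole
Product: 23 5-{[(3S,4E)-3-methyl-5-phenylpent-4-en-1-yl]sulfonyl}-1-phenyl-1H-tetrazole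
Conditions: H2O2 (30%), (NH4)6Mo7O24·4H2O (cat.), EtOH, 0 °C → rt
Reagents that add atoms: hydrogen peroxide, OO
Why: Molybdate-catalysed oxidation of sulfide to sulfone, which is much faster than epoxidation of the unactivated styrene.

Step 18
Reactants: 17 (2R)-3-[(3S,4S,6S)-3-(2,2-dimethoxyethyl)-4,6-dimethyl-1,2-dioxan-6-yl]-2-methylpropanal; 23 5-{[(3S,4E)-3-methyl-5-phenylpent-4-en-1-yl]sulfonyl}-1-phenyl-1H-tetrazole
Product: 24 (3S,4S,6R)-3-(2,2-dimethoxyethyl)-4,6-dimethyl-6-[(2R,3E,6S,7E)-2,6-dimethyl-8-phenylocta-3,7-dien-1-yl]-1,2-dioxane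
Conditions: 23, KN(SiMe3)2, DME, −78 °C; then 17, −78 °C → rt
Reagents that add atoms: none
Why: Julia–Kocienski olefination; addition, Smiles rearrangement and loss of SO2 and tetrazolate should give the E C9=C10 alkene (potassium base in DME). The sulfone is metalated first, so the α-chiral aldehyde meets no free base.

Step 19
Reactants: 24 (3S,4S,6R)-3-(2,2-dimethoxyethyl)-4,6-dimethyl-6-[(2R,3E,6S,7E)-2,6-dimethyl-8-phenylocta-3,7-dien-1-yl]-1,2-dioxane
Product: 25 2-{(3S,4S,6R)-4,6-dimethyl-6-[(2R,3E,6S,7E)-2,6-dimethyl-8-phenylocta-3,7-dien-1-yl]-1,2-dioxan-3-yl}acetaldehyde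
Conditions: TsOH·H2O (cat.), acetone/H2O (10:1), rt
Reagents that add atoms: water, O
Why: Acid-catalysed acetal hydrolysis; the dialkyl peroxide and the isolated alkenes tolerate dilute acid, and no base is present that could open the β-peroxy aldehyde.

Step 20
Reactants: 25 2-{(3S,4S,6R)-4,6-dimethyl-6-[(2R,3E,6S,7E)-2,6-dimethyl-8-phenylocta-3,7-dien-1-yl]-1,2-dioxan-3-yl}acetaldehyde
Product: 26 2-{(3S,4S,6R)-4,6-dimethyl-6-[(2R,3E,6S,7E)-2,6-dimethyl-8-phenylocta-3,7-dien-1-yl]-1,2-dioxan-3-yl}acetic acid (CNP0179089.2)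
Conditions: NaClO2, NaH2PO4, 2-methyl-2-butene, tBuOH/H2O, 0 °C
Reagents that add atoms: sodium chlorite, [Na+].[O-]Cl=O
Why: Pinnick oxidation at weakly acidic pH; the alkene scavenger takes up hypochlorite so the diene and styrene survive, and the peroxide is inert to chlorite.

## Compound list

1 | m-xylene | Cc1cccc(C)c1 | starting material
2 | (1S,2R)-3,5-dimethylcyclohexa-3,5-diene-1,2-diol | O[C@H]1C=C(C)C=C(C)[C@H]1O | intermediate
3 | (3aR,7aS)-2,2,4,6-tetramethyl-3a,7a-dihydro-1,3-benzodioxole | CC1(C)O[C@H]2C=C(C)C=C(C)[C@H]2O1 | intermediate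
4 | (1S,4R,7S,8R)-7,8-(isopropylidenedioxy)-1,5-dimethyl-2,3-dioxabicyclo[2.2.2]oct-5-ene (peroxide bridge anti to the acetonide) | C[C@]12OO[C@H](C(C)=C1)[C@@H]1OC(C)(C)O[C@@H]12 | intermediate
5 | (1S,4R,5S,7S,8R)-7,8-(isopropylidenedioxy)-1,5-dimethyl-2,3-dioxabicyclo[2.2.2]octane (C5 methyl syn to the acetonide bridge) | C[C@]12OO[C@H]([C@@H](C)C1)[C@@H]1OC(C)(C)O[C@@H]12 | intermediate
6 | (1S,4R,5S,7S,8R)-1,5-dimethyl-2,3-dioxabicyclo[2.2.2]octane-7,8-diol | C[C@]12OO[C@H]([C@@H](C)C1)[C@H](O)[C@@H]2O | intermediate (not isolated)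
7 | (3R,4S,6S)-4,6-dimethyl-1,2-dioxane-3,6-dicarbaldehyde (both formyl groups and the C4 methyl cis) | O=C[C@]1(C)C[C@H](C)[C@H](C=O)OO1 | intermediate
8 | (3R,4S,6S)-3-(2-methoxyethenyl)-4,6-dimethyl-1,2-dioxane-6-carbaldehyde (E/Z mixture, E drawn) | O=C[C@]1(C)C[C@H](C)[C@H](/C=C/OC)OO1 | intermediate
9 | (R)-4-benzyloxazolidin-2-one | O=C1N[C@H](Cc2ccccc2)CO1 | starting material
10 | (R)-4-benzyl-3-(2-bromoacetyl)oxazolidin-2-one | BrCC(=O)N1[C@H](Cc2ccccc2)COC1=O | intermediate
11 | diethyl {2-[(R)-4-benzyl-2-oxooxazolidin-3-yl]-2-oxoethyl}phosphonate | CCOP(=O)(OCC)CC(=O)N1[C@H](Cc2ccccc2)COC1=O | intermediate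
12 | (R)-4-benzyl-3-{(E)-3-[(3R,4S,6S)-3-(2-methoxyethenyl)-4,6-dimethyl-1,2-dioxan-6-yl]prop-2-enoyl}oxazolidin-2-one (enol ether E/Z, E drawn) | O=C(/C=C/[C@]1(C)C[C@H](C)[C@H](/C=C/OC)OO1)N1[C@H](Cc2ccccc2)COC1=O | intermediate
13 | (R)-4-benzyl-3-{(E)-3-[(3S,4S,6S)-3-(2,2-dimethoxyethyl)-4,6-dimethyl-1,2-dioxan-6-yl]prop-2-enoyl}oxazolidin-2-one | O=C(/C=C/[C@]1(C)C[C@H](C)[C@H](CC(OC)OC)OO1)N1[C@H](Cc2ccccc2)COC1=O | intermediate (not isolated)
14 | (R)-4-benzyl-3-{3-[(3S,4S,6R)-3-(2,2-dimethoxyethyl)-4,6-dimethyl-1,2-dioxan-6-yl]propanoyl}oxazolidin-2-one | O=C(CC[C@]1(C)C[C@H](C)[C@H](CC(OC)OC)OO1)N1[C@H](Cc2ccccc2)COC1=O | intermediate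
15 | (R)-4-benzyl-3-{(2R)-3-[(3S,4S,6S)-3-(2,2-dimethoxyethyl)-4,6-dimethyl-1,2-dioxan-6-yl]-2-methylpropanoyl}oxazolidin-2-one | O=C([C@H](C)C[C@]1(C)C[C@H](C)[C@H](CC(OC)OC)OO1)N1[C@H](Cc2ccccc2)COC1=O | intermediate
16 | (2R)-3-[(3S,4S,6R)-3-(2,2-dimethoxyethyl)-4,6-dimethyl-1,2-dioxan-6-yl]-2-methylpropan-1-ol | OC[C@H](C)C[C@]1(C)C[C@H](C)[C@H](CC(OC)OC)OO1 | intermediate
17 | (2R)-3-[(3S,4S,6S)-3-(2,2-dimethoxyethyl)-4,6-dimethyl-1,2-dioxan-6-yl]-2-methylpropanal | O=C[C@H](C)C[C@]1(C)C[C@H](C)[C@H](CC(OC)OC)OO1 | intermediate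
18 | (E)-2-phenylvinylboronic acid | OB(O)/C=C/c1ccccc1 | starting material
19 | tert-butyl (E)-but-2-enoate | C/C=C/C(=O)OC(C)(C)C | starting material
20 | tert-butyl (3S,4E)-3-methyl-5-phenylpent-4-enoate | C[C@H](/C=C/c1ccccc1)CC(=O)OC(C)(C)C | intermediate
21 | (3S,4E)-3-methyl-5-phenylpent-4-en-1-ol | C[C@H](/C=C/c1ccccc1)CCO | intermediate
22 | 5-{[(3S,4E)-3-methyl-5-phenylpent-4-en-1-yl]sulfanyl}-1-phenyl-1H-tetrazole | C[C@H](/C=C/c1ccccc1)CCSc1nnnn1-c1ccccc1 | intermediate
23 | 5-{[(3S,4E)-3-methyl-5-phenylpent-4-en-1-yl]sulfonyl}-1-phenyl-1H-tetrazole | C[C@H](/C=C/c1ccccc1)CCS(=O)(=O)c1nnnn1-c1ccccc1 | intermediate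
24 | (3S,4S,6R)-3-(2,2-dimethoxyethyl)-4,6-dimethyl-6-[(2R,3E,6S,7E)-2,6-dimethyl-8-phenylocta-3,7-dien-1-yl]-1,2-dioxane | C[C@H](/C=C/c1ccccc1)C/C=C/[C@H](C)C[C@]1(C)C[C@H](C)[C@H](CC(OC)OC)OO1 | intermediate
25 | 2-{(3S,4S,6R)-4,6-dimethyl-6-[(2R,3E,6S,7E)-2,6-dimethyl-8-phenylocta-3,7-dien-1-yl]-1,2-dioxan-3-yl}acetaldehyde | C[C@H](/C=C/c1ccccc1)C/C=C/[C@H](C)C[C@]1(C)C[C@H](C)[C@H](CC=O)OO1 | intermediate
26 | 2-{(3S,4S,6R)-4,6-dimethyl-6-[(2R,3E,6S,7E)-2,6-dimethyl-8-phenylocta-3,7-dien-1-yl]-1,2-dioxan-3-yl}acetic acid | C[C@H](/C=C/c1ccccc1)C/C=C/[C@H](C)C[C@]1(C)C[C@H](C)[C@H](CC(=O)O)OO1 | target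

## Step count and least certain steps

Total: 20 steps. Longest linear sequence: 14 steps (1–6, 9–13, 18–20).

**Step 3 (key step).**
- What may go wrong: ene reaction at the allylic methyl groups competes with cycloaddition. The diene can dimerise before it is oxygenated. The unsaturated endoperoxide, which has a bridgehead C–H, can rearrange by base or heat before it is reduced.
- Fallback: oxygenate 3 with ground-state O2 under aminium radical-cation catalysis (tris(4-bromophenyl)aminium hexachloroantimonate, CH2Cl2, −78 °C, dark). This is a chain process through the diene radical cation; it has no ene channel and still adds anti to the acetonide. It sets out from 3 and comes back at 4 without any new compound (F0).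

**Step 6.**
- What may go wrong: loss of site selectivity between the two formyl groups, or base-induced fragmentation at C3–H before the ylide has added.
- Fallback: differentiate the two carbons before the ring is opened. Setting out from diol 6 (isolated), one equivalent of Dess–Martin periodinane should oxidise the less hindered C7 hydroxyl, which is remote from the C4 methyl, to (1S,4R,5S,8S)-8-hydroxy-1,5-dimethyl-2,3-dioxabicyclo[2.2.2]octan-7-one F1.
- Pb(OAc)4 in MeOH/benzene cleaves this ketol to methyl (3R,4S,6S)-3-formyl-4,6-dimethyl-1,2-dioxane-6-carboxylate F2.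
- The single aldehyde of F2 takes the same Wittig reagent to give methyl (3R,4S,6S)-3-(2-methoxyethenyl)-4,6-dimethyl-1,2-dioxane-6-carboxylate F3.
- iBu2AlH (CH2Cl2, −78 °C) reduces the ester to the aldehyde, and the route is rejoined at 8.

**Step 11.**
- What may go wrong: intramolecular attack of the C8 enolate on the γ O–O bond (oxetane formation with ring opening) competes with methylation, or the auxiliary control is eroded.
- Fallback: create C8 without a carbanion. Setting out from 8, a Wittig reaction with Ph3P=C(CH3)CHO gives (E)-3-[(3R,4S,6S)-3-(2-methoxyethenyl)-4,6-dimethyl-1,2-dioxan-6-yl]-2-methylprop-2-enal F4.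
- An ene-reductase of the Old Yellow Enzyme family, screened for the R product (NADPH recycling, pH 7), reduces F4 to (2R)-3-[(3R,4S,6S)-3-(2-methoxyethenyl)-4,6-dimethyl-1,2-dioxan-6-yl]-2-methylpropanal F5.
- Julia–Kocienski coupling with 23 gives (3R,4S,6R)-3-(2-methoxyethenyl)-4,6-dimethyl-6-[(2R,3E,6S,7E)-2,6-dimethyl-8-phenylocta-3,7-dien-1-yl]-1,2-dioxane F6.
- Dilute aqueous acid hydrolyses the enol ether, and the route is rejoined at 25.

**Step 14.**
- What may go wrong: protodeboronation of the alkenylboronic acid, low enantioselectivity with an acyclic enoate, or the opposite sense of induction.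
- Fallback: a stereospecific route with a purchased stereocentre. (R,E)-4-Phenylbut-3-en-2-ol F7 (bought) is acetylated to (R,E)-4-phenylbut-3-en-2-yl acetate F8.
- Tsuji–Trost alkylation with NaCH(CO2Me)2 and Pd(PPh3)4 (zerovalent palladium, THF) proceeds with net retention at the methyl-bearing terminus and gives dimethyl 2-[(R,E)-4-phenylbut-3-en-2-yl]malonate F9.
- Krapcho dealkoxycarbonylation (NaCl, wet DMSO, 150 °C) gives methyl (3S,4E)-3-methyl-5-phenylpent-4-enoate F10.
- LiAlH4 reduction rejoins the route at 21.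

## Further compounds

F0 | step 3 | none | none
F1 | step 6 | (1S,4R,5S,8S)-8-hydroxy-1,5-dimethyl-2,3-dioxabicyclo[2.2.2]octan-7-one | C[C@]12OO[C@H]([C@@H](C)C1)[C@H](O)C2=O
F2 | step 6 | methyl (3R,4S,6S)-3-formyl-4,6-dimethyl-1,2-dioxane-6-carboxylate | COC(=O)[C@]1(C)C[C@H](C)[C@H](C=O)OO1
F3 | step 6 | methyl (3R,4S,6S)-3-(2-methoxyethenyl)-4,6-dimethyl-1,2-dioxane-6-carboxylate (E/Z, E drawn) | COC(=O)[C@]1(C)C[C@H](C)[C@H](/C=C/OC)OO1
F4 | step 11 | (E)-3-[(3R,4S,6S)-3-(2-methoxyethenyl)-4,6-dimethyl-1,2-dioxan-6-yl]-2-methylprop-2-enal | O=C/C(C)=C/[C@]1(C)C[C@H](C)[C@H](/C=C/OC)OO1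
F5 | step 11 | (2R)-3-[(3R,4S,6S)-3-(2-methoxyethenyl)-4,6-dimethyl-1,2-dioxan-6-yl]-2-methylpropanal | O=C[C@H](C)C[C@]1(C)C[C@H](C)[C@H](/C=C/OC)OO1
F6 | step 11 | (3R,4S,6R)-3-(2-methoxyethenyl)-4,6-dimethyl-6-[(2R,3E,6S,7E)-2,6-dimethyl-8-phenylocta-3,7-dien-1-yl]-1,2-dioxane | C[C@H](/C=C/c1ccccc1)C/C=C/[C@H](C)C[C@]1(C)C[C@H](C)[C@H](/C=C/OC)OO1
F7 | step 14 | (R,E)-4-phenylbut-3-en-2-ol | C[C@@H](O)/C=C/c1ccccc1
F8 | step 14 | (R,E)-4-phenylbut-3-en-2-yl acetate | C[C@@H](OC(C)=O)/C=C/c1ccccc1
F9 | step 14 | dimethyl 2-[(R,E)-4-phenylbut-3-en-2-yl]malonate | C[C@@H](C(C(=O)OC)C(=O)OC)/C=C/c1ccccc1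
F10 | step 14 | methyl (3S,4E)-3-methyl-5-phenylpent-4-enoate | C[C@@H](CC(=O)OC)/C=C/c1ccccc1
A1 | alternative 1 | methyl (2E,4S,6R,8R,9E,12S,13E)-6-hydroperoxy-4,6,8,12-tetramethyl-14-phenyltetradeca-2,9,13-trienoate (would form with its C6 epimer) | C[C@H](/C=C/c1ccccc1)C/C=C/[C@H](C)C[C@@](C)(OO)C[C@H](C)/C=C/C(=O)OC
A2 | alternative 2 | methyl (2E,4S,6S,7S,8S,9E,12S,13E)-6-hydroperoxy-7-hydroxy-4,6,8,12-tetramethyl-14-phenyltetradeca-2,9,13-trienoate | C[C@H](/C=C/c1ccccc1)C/C=C/[C@H](C)[C@H](O)[C@@](C)(OO)C[C@H](C)/C=C/C(=O)OC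
A3 | alternative 3 | methyl 2-[(3S,4S)-6-methoxy-4,6-dimethyl-1,2-dioxan-3-yl]acetate (both C6 epimers) | COC1(C)C[C@H](C)[C@H](CC(=O)OC)OO1
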